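**Plan**

Numbering (clerodane type): ring B = C1–C4, C5, C10; ring A = C5–C10; ring C = C1, C10, C9, C11, C12, C13, C16; C17 is the methylene carbon on C8, C18 the lactone carbonyl on C4, C19 the OCH2 on C5, C20 the methyl on C9; β is the face of H-10.
Cuts, in retrosynthetic order: C12=O from its dithiolane; C1–C16 (ring C); the C7 acetate; C4–C18 and C18–O (CO insertion into a C4 dienyl triflate); C12–C13 (3-furyl Grignard on a Weinreb amide); C8=C17; C7–O; C9–C11 (reductive alkylation); C9=C10 and C5–C6 (annulation of ring A onto ring B); C5–C19 (formaldehyde aldol).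
Forward order: cyclohexane-1,3-dione is ring B; Michael addition, hydroxymethylation and an amino-acid-mediated aldol condensation add C19 and ring A; Birch alkylation adds the C9 arm; ring A is oxygenated and methylenated; ring B is taken to the C1=C2–C3=C4 dienyl triflate; furan and dithiolane are placed on the arm; carbonylation closes the lactone; ring C closes last.
Enabling feature: C1 is the δ-carbon of the dienyl lactone C18(=O)–C4=C3–C2=C1 in ring B, and C16, the furan α-carbon next to C13, is held over it by the arm C11–C12–C13 from C9, so the C1–C16 bond is a vinylogous (1,6) Friedel–Crafts alkylation that makes the seven-membered ring C.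
Stereochemistry: C5 from the enantioselective aldol condensation; C10 and C9 from the Birch reductive alkylation (trans fusion, alkylation anti to the C5 CH2OSi group); C7 from β-face Rubottom oxidation; C1 from the β-disposed tether in the ring closure.

Key step: step 19

Remark: the sense of induction in step 4 is assumed to follow the angular-methyl series, in which D-phenylalanine gives the enedione topology needed here (C5 R).

**Route**

Step 1
Reactants: 1 cyclohexane-1,3-dione; 2 pent-1-en-3-one
Product: 3 2-(3-oxopentyl)cyclohexane-1,3-dione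
Conditions: H2O, rt (1 in slight excess)
Reagents that add atoms: none
Why: Michael addition of the acidic 1,3-dione to the enone proceeds in water without added base and should stop at the mono-adduct when the dione is in slight excess.

Step 2
Reactants: 3 2-(3-oxopentyl)cyclohexane-1,3-dione
Product: 4 2-(hydroxymethyl)-2-(3-oxopentyl)cyclohexane-1,3-dione
Conditions: aq. CH2O (37%), NaHCO3 (cat.), THF/H2O, 0 °C → rt
Reagents that add atoms: formaldehyde, C=O
Why: aldol addition (hydroxymethylation) of the 2-monosubstituted 1,3-dione to formaldehyde installs C19 on the future C5.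

Step 3
Reactants: 4 hydroxymethyl triketone
Product: 5 2-(3-oxopentyl)-2-(triisopropylsilyloxymethyl)cyclohexane-1,3-dione
Conditions: TIPSOTf, 2,6-lutidine, CH2Cl2, −78 → 0 °C
Reagents that add atoms: triisopropylsilyl trifluoromethanesulfonate, CC(C)[Si](C(C)C)(C(C)C)OS(=O)(=O)C(F)(F)F
Why: silylation of the primary alcohol with a silyl triflate at low temperature outruns retro-aldol loss of formaldehyde and gives an ether stable to acid, base and dissolving metal.

Step 4
Reactants: 5 silyl ether triketone
Product: 6 (8aR)-5-methyl-8a-(triisopropylsilyloxymethyl)-3,4,8,8a-tetrahydronaphthalene-1,6(2H,7H)-dione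
Conditions: D-phenylalanine (1 equiv), (1R)-(−)-10-camphorsulfonic acid (0.5 equiv), DMF, 30 → 65 °C
Reagents that add atoms: none
Why: Hajos–Parrish–Eder–Sauer–Wiechert-type enamine aldol condensation in which the amino acid selects one of the two enantiotopic ring carbonyls, setting the C5 quaternary centre while forming C9=C10.

Step 5
Reactants: 6 bicyclic enedione
Product: 7 C4 ethylene ketal of 6
Conditions: HOCH2CH2OH, p-TsOH·H2O, 4 Å MS, rt
Reagents that add atoms: ethane-1,2-diol, OCCO
Why: acid-catalysed ketalisation is selective for the saturated C4 ketone because the C8 carbonyl is deactivated by conjugation.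

Step 6
Reactants: 7 ketal enone; 8 ethyl bromoacetate
Product: 10 C9-alkylated trans-decalone ethyl ester, via lithium enolate 9 (not isolated)
Conditions: Li, NH3 (l)/THF, t-BuOH (1 equiv), −78 → −33 °C; isoprene; then 8, THF, −78 → 0 °C
Reagents that add atoms: none
Why: Birch-type dissolving-metal reduction protonates C10 trans to the C5 substituent, and the C8 enolate is alkylated at C9 from the β face, anti to the axial C5 CH2OSi group, so C20 stays α and the ester arm is β.

Step 7
Reactants: 10 keto ester
Product: 11 C7=C8 tert-butyldimethylsilyl enol ether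
Conditions: TBSOTf, Et3N, CH2Cl2, 0 °C → rt
Reagents that add atoms: tert-butyldimethylsilyl trifluoromethanesulfonate, CC(C)(C)[Si](C)(C)OS(=O)(=O)C(F)(F)F
Why: soft enolisation with silyl triflate and amine can only go toward C7, since C9 is quaternary, and leaves the ester untouched.

Step 8
Reactants: 11 silyl enol ether
Product: 12 7β-(tert-butyldimethylsilyloxy) C8 ketone
Conditions: mCPBA, NaHCO3, CH2Cl2, −20 → 0 °C
Reagents that add atoms: 3-chloroperoxybenzoic acid, OOC(=O)c1cccc(Cl)c1
Why: Rubottom oxidation in which the peracid attacks the enol ether from the β face, away from the axial C19 and C20 groups, and a 1,4-silyl shift gives the equatorial 7β-silyloxy ketone.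

Step 9
Reactants: 12 α-silyloxy ketone
Product: 13 8-methylidene compound
Conditions: Zn, CH2Br2, TiCl4, THF/CH2Cl2, 0 °C → rt
Reagents that add atoms: dibromomethane, BrCBr
Why: Takai–Lombardo methylenation converts hindered, enolisable α-oxygenated ketones into methylene compounds without epimerising C7 and without attacking the ester or the ketal.

Step 10
Reactants: 13 methylidene ketal
Product: 14 C4 ketone
Conditions: PPTS, acetone/H2O, 60 °C
Reagents that add atoms: water, O
Why: mild acid-catalysed ketal hydrolysis releases the C4 ketone while both silyl ethers and the allylic system should be retained.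

Step 11
Reactants: 14 C4 ketone
Product: 15 C2=C3 enone
Conditions: IBX, DMSO/PhMe, 70 °C
Reagents that add atoms: none
Why: IBX-mediated α,β-dehydrogenation of the ketone can only introduce the C2=C3 double bond, because the other α-carbon, C5, is quaternary.

Step 12
Reactants: 15 enone
Product: 16 C1=C2–C3=C4 dienyl triflate
Conditions: Tf2O, 2,6-di-tert-butyl-4-methylpyridine, CH2Cl2, 0 °C → rt
Reagents that add atoms: trifluoromethanesulfonic anhydride, O=S(=O)(OS(=O)(=O)C(F)(F)F)C(F)(F)F
Why: dienol triflate formation by O-triflation of the enone and loss of a C1 proton, the only one available to the vinylogous system, gives the linear dienyl triflate without enolising the ester.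

Step 13
Reactants: 16 dienyl triflate ethyl ester
Product: 17 Weinreb amide
Conditions: Me(MeO)NH·HCl, i-PrMgCl, THF, −20 → 0 °C
Reagents that add atoms: N,O-dimethylhydroxylamine hydrochloride, CNOC.Cl
Why: Weinreb amide formation by aminolysis of the ester with the chloromagnesium amide, which uses up the Grignard reagent as base so that the dienyl triflate and silyl ethers are not attacked.

Step 14
Reactants: 17 Weinreb amide; 18 3-bromofuran
Product: 21 furan-3-yl ketone, via 3-lithiofuran 19 (not isolated), via 3-furylmagnesium bromide 20 (not isolated)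
Conditions: 18, n-BuLi, THF, −78 °C; MgBr2·OEt2; then 17, −78 → 0 °C; aq. NH4Cl
Reagents that add atoms: none
Why: Weinreb ketone synthesis in which bromine–lithium exchange and transmetalation to magnesium give a 3-furyl nucleophile that adds once to the amide as a stable chelate and does not attack the vinyl triflate.

Step 15
Reactants: 21 furyl ketone
Product: 22 C12 1,3-dithiolane
Conditions: HSCH2CH2SH, Zn(OTf)2, ClCH2CH2Cl, 45 °C
Reagents that add atoms: ethane-1,2-dithiol, SCCS
Why: Lewis-acid-catalysed thioketalisation of the only ketone turns C12 into an sp3 carbon so that the furan is electron-rich again, and the electron-poor dienyl triflate should not react with the thiol.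

Step 16
Reactants: 22 dithiolane bis-silyl ether
Product: 23 7β,19-diol
Conditions: HF·pyridine, pyridine, THF, 0 °C → rt
Reagents that add atoms: none
Why: fluoride-mediated cleavage of both silyl ethers under buffered acidic conditions that spare the vinyl triflate, the dithiolane and the furan.

Step 17
Reactants: 23 diol dienyl triflate
Product: 24 dienyl 18,19-lactone with free 7β-hydroxyl
Conditions: Pd(PPh3)4 (10 mol %), CO (1 atm), i-Pr2NEt, LiCl, DMF, 60 °C
Reagents that add atoms: carbon monoxide, [C-]#[O+]
Why: carbonylative lactonisation in which zerovalent palladium inserts into the C4–OTf bond, CO insertion gives an acylpalladium species and the C19 hydroxyl captures it to close the five-membered lactone, while the thioketal is expected to be tolerated by the phosphine-ligated catalyst.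

Step 18
Reactants: 24 lactone alcohol
Product: 25 7β-acetate dienyl lactone
Conditions: Ac2O, pyridine, DMAP (cat.), CH2Cl2, 0 °C → rt
Reagents that add atoms: acetic anhydride, CC(=O)OC(C)=O
Why: DMAP-catalysed acylation of the remaining secondary alcohol under conditions too weakly basic to deprotonate the dienyl lactone.

Step 19
Reactants: 25 dienyl lactone with furan-3-yl dithiolane arm
Product: 27 ring C closed dithiolane lactone, via deconjugated lactone 26 (not isolated)
Conditions: Me2AlCl (3 equiv), CH2Cl2, −78 → −20 °C; aq. KNaC4H4O6; then DBU (0.2 equiv), CH2Cl2, rt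
Reagents that add atoms: none
Why: Me2AlCl binds the lactone carbonyl and makes C1, the δ-carbon of the C1=C2–C3=C4–C18=O system, electrophilic; the furan α-carbon C16 attacks it, the Wheland intermediate rearomatises by proton loss, and the aluminium dienolate is protonated on work-up, DBU then moving any C2=C3 isomer 26 into conjugation. The closest known reaction type is the acid-promoted intramolecular Friedel–Crafts conjugate addition of furans to enones, extended by one double bond as in 1,6-additions of electron-rich arenes to dienyl carbonyl compounds. Ring C closes in a 7-exo-trig mode. The new C1 stereocentre is set by the tether: C11 is β and equatorial on C9, so C16 can reach only the β face of C1, which leaves H-1 α and ring C trans-diequatorially fused. The step needs δ- over β-attack on the lactone and α- over β-attack by the furan: C3 is out of reach of the three-atom arm, C16 is the more nucleophilic of the two furan carbons flanking C13, and the dithiolane keeps the furan electron-rich. The proton-scavenging aluminium reagent at low temperature should leave the allylic acetate and the exocyclic alkene untouched.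

Step 20
Reactants: 27 C12 dithiolane of the target
Product: 28 CNP0273675.1
Conditions: PhI(OCOCF3)2, NaHCO3, MeCN/H2O (9:1), 0 °C
Reagents that add atoms: water, O
Why: oxidative hydrolysis of the dithioketal by the hypervalent iodine reagent should be faster than oxidation of the furan or the alkenes and unveils the C12 ketone.

**Compound list**

1 | cyclohexane-1,3-dione | O=C1CCCC(=O)C1 | starting material
2 | pent-1-en-3-one (ethyl vinyl ketone) | CCC(=O)C=C | starting material
3 | 2-(3-oxopentyl)cyclohexane-1,3-dione | CCC(=O)CCC1C(=O)CCCC1=O | intermediate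
4 | 2-(hydroxymethyl)-2-(3-oxopentyl)cyclohexane-1,3-dione | CCC(=O)CCC1(CO)C(=O)CCCC1=O | intermediate
5 | 2-(3-oxopentyl)-2-(triisopropylsilyloxymethyl)cyclohexane-1,3-dione | CCC(=O)CCC1(CO[Si](C(C)C)(C(C)C)C(C)C)C(=O)CCCC1=O | intermediate
6 | (8aR)-5-methyl-8a-(triisopropylsilyloxymethyl)-3,4,8,8a-tetrahydronaphthalene-1,6(2H,7H)-dione (C4 and C8 ketones, C9=C10, C5 R) | O=C1CC[C@@]2(CO[Si](C(C)C)(C(C)C)C(C)C)C(=O)CCCC2=C1C | intermediate
7 | C4 ethylene ketal (1,3-dioxolane) of 6; C8 enone and C5 configuration retained | O=C1CC[C@@]2(CO[Si](C(C)C)(C(C)C)C(C)C)C3(OCCO3)CCCC2=C1C | intermediate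
8 | ethyl bromoacetate | CCOC(=O)CBr | starting material
9 | lithium C8(OLi)=C9 enolate of the reduced ketal, 10β-H, 5α-CH2OTIPS (trans-fused) | CC1=C(O[Li])CC[C@@]2(CO[Si](C(C)C)(C(C)C)C(C)C)C3(OCCO3)CCC[C@H]12 | intermediate (not isolated)
10 | ethyl 2-[4,4-(ethylenedioxy)-9α-methyl-8-oxo-5α-(triisopropylsilyloxymethyl)-10β-H-decalin-9β-yl]acetate | O=C1CC[C@@]2(CO[Si](C(C)C)(C(C)C)C(C)C)C3(OCCO3)CCC[C@@H]2[C@@]1(C)CC(=O)OCC | intermediate
11 | C7=C8 tert-butyldimethylsilyl enol ether of 10 | CC(C)(C)[Si](C)(C)OC1=CC[C@@]2(CO[Si](C(C)C)(C(C)C)C(C)C)C3(OCCO3)CCC[C@@H]2[C@@]1(C)CC(=O)OCC | intermediate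
12 | 7β-(tert-butyldimethylsilyloxy) derivative of 10 (C8 ketone, equatorial 7β-OTBS) | O=C1[C@@H](O[Si](C)(C)C(C)(C)C)C[C@@]2(CO[Si](C(C)C)(C(C)C)C(C)C)C3(OCCO3)CCC[C@@H]2[C@@]1(C)CC(=O)OCC | intermediate
13 | 8-methylidene compound (C8=C17; 7β-OTBS, C4 ketal, 5α-CH2OTIPS, 9β-CH2CO2Et, 9α-Me, 10β-H) | C=C1[C@@H](O[Si](C)(C)C(C)(C)C)C[C@@]2(CO[Si](C(C)C)(C(C)C)C(C)C)C3(OCCO3)CCC[C@@H]2[C@@]1(C)CC(=O)OCC | intermediate
14 | C4 ketone from 13 | C=C1[C@@H](O[Si](C)(C)C(C)(C)C)C[C@@]2(CO[Si](C(C)C)(C(C)C)C(C)C)C(=O)CCC[C@@H]2[C@@]1(C)CC(=O)OCC | intermediate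
15 | C2=C3 enone (4-oxo) from 14 | C=C1[C@@H](O[Si](C)(C)C(C)(C)C)C[C@@]2(CO[Si](C(C)C)(C(C)C)C(C)C)C(=O)C=CC[C@@H]2[C@@]1(C)CC(=O)OCC | intermediate
16 | C1=C2–C3=C4 dienyl triflate (C4–OTf), ethyl ester arm | C=C1[C@@H](O[Si](C)(C)C(C)(C)C)C[C@@]2(CO[Si](C(C)C)(C(C)C)C(C)C)C(OS(=O)(=O)C(F)(F)F)=CC=C[C@@H]2[C@@]1(C)CC(=O)OCC | intermediate
17 | N-methoxy-N-methylamide (Weinreb amide) of the C9 arm of 16 | C=C1[C@@H](O[Si](C)(C)C(C)(C)C)C[C@@]2(CO[Si](C(C)C)(C(C)C)C(C)C)C(OS(=O)(=O)C(F)(F)F)=CC=C[C@@H]2[C@@]1(C)CC(=O)N(C)OC | intermediate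
18 | 3-bromofuran | Brc1ccoc1 | starting material
19 | 3-lithiofuran | [Li]c1ccoc1 | intermediate (not isolated)
20 | 3-furylmagnesium bromide | Br[Mg]c1ccoc1 | intermediate (not isolated)
21 | furan-3-yl ketone (C12=O) with dienyl triflate and both silyl ethers | C=C1[C@@H](O[Si](C)(C)C(C)(C)C)C[C@@]2(CO[Si](C(C)C)(C(C)C)C(C)C)C(OS(=O)(=O)C(F)(F)F)=CC=C[C@@H]2[C@@]1(C)CC(=O)c1ccoc1 | intermediate
22 | C12 1,3-dithiolane of 21 | C=C1[C@@H](O[Si](C)(C)C(C)(C)C)C[C@@]2(CO[Si](C(C)C)(C(C)C)C(C)C)C(OS(=O)(=O)C(F)(F)F)=CC=C[C@@H]2[C@@]1(C)CC1(SCCS1)c1ccoc1 | intermediate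
23 | 7β,19-diol dienyl triflate with furan-3-yl dithiolane arm | C=C1[C@@H](O)C[C@@]2(CO)C(OS(=O)(=O)C(F)(F)F)=CC=C[C@@H]2[C@@]1(C)CC1(SCCS1)c1ccoc1 | intermediate
24 | dienyl 18,19-lactone (C1=C2, C3=C4) with 7β-OH and furan-3-yl dithiolane arm | C=C1[C@@H](O)C[C@@]23COC(=O)C2=CC=C[C@@H]3[C@@]1(C)CC1(SCCS1)c1ccoc1 | intermediate
25 | 7β-acetate of 24 (key-step precursor) | C=C1[C@@H](OC(C)=O)C[C@@]23COC(=O)C2=CC=C[C@@H]3[C@@]1(C)CC1(SCCS1)c1ccoc1 | intermediate
26 | ring C closed lactone with C2=C3 and C4–H (either C4 epimer) | C=C1[C@@H](OC(C)=O)C[C@@]23COC(=O)C2C=C[C@H]2c4occc4C4(SCCS4)C[C@]1(C)[C@@H]23 | intermediate (not isolated)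
27 | C12 dithiolane of the target (C1–C16 bond, 1α-H, C3=C4 lactone) | C=C1[C@@H](OC(C)=O)C[C@@]23COC(=O)C2=CC[C@H]2c4occc4C4(SCCS4)C[C@]1(C)[C@@H]23 | intermediate
28 | CNP0273675.1 (7β-acetoxy-12-oxo 18,19-olide with furan-fused cycloheptanone ring C; 1α-H, 10β-H) | C=C1[C@@H](OC(C)=O)C[C@@]23COC(=O)C2=CC[C@H]2c4occc4C(=O)C[C@]1(C)[C@@H]23 | target

**Summary**

Total step count: 20. Longest linear sequence: 20 steps, from cyclohexane-1,3-dione; pent-1-en-3-one, ethyl bromoacetate and 3-bromofuran enter as purchased.

Steps most likely to fail: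

Step 19. The furan may add too slowly to the weakly electrophilic δ-carbon, so that Lewis-acid-induced ionisation of the allylic acetate or oligomerisation of the furan overtakes ring closure. The fallback forms the same C1–C16 bond by a reductive Heck cyclisation instead of an acid-promoted arene attack. It sets out from Weinreb amide 17. 3-Bromofuran 18 is lithiated at C2 (LDA, THF, −78 °C) and chlorinated with C2Cl6 to 3-bromo-2-chlorofuran F1. Bromine–lithium exchange (n-BuLi, −78 °C), transmetalation with MgBr2·OEt2 and addition to 17 give the 2-chlorofuran-3-yl ketone F2. Thioketalisation as in step 15 gives the chlorofuryl dithiolane F3, HF·pyridine the chlorofuryl diol F4, and carbonylative lactonisation as in step 17 the chlorofuryl dienyl lactone alcohol F5; Pd(PPh3)4 should not insert into the C–Cl bond. With Pd(OAc)2, P(t-Bu)3·HBF4, HCO2Na and Et4NCl in DMF at 80 °C, oxidative addition at C16–Cl, 7-exo syn-carbopalladation of C1=C2 from the β face and formate reduction of the resulting allylpalladium species, followed by DBU, should give the ring C closed 7β-alcohol F6. The 7β-hydroxyl is left free in this step so that no allylic acetate meets zerovalent palladium. Acetylation as in step 18 returns to the route at 27.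

Step 17. Coordination of the dithiolane sulfur atoms to palladium may stall oxidative addition or CO insertion, and the dienyl triflate may then be lost by slow solvolysis at 60 °C. The fallback carbonylates before sulfur is present and changes the order of masking. Ketone 21 is desilylated with HF·pyridine to the keto diol F7, carbonylative lactonisation gives the keto dienyl lactone alcohol F8, and acetylation gives the keto acetate F9. The furyl ketone is then thioketalised under thiol-free conditions with Me3SiSCH2CH2SSiMe3 and ZnI2 (Et2O, 0 °C → rt), which rejoins the route at 25.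

Step 4. The bulky silyloxymethyl group at the prochiral centre may weaken discrimination between the two enantiotopic ring carbonyls or slow the enamine aldol step, giving low enantiomeric purity. The fallback replaces catalytic desymmetrisation by resolution. Triketone 5 is cyclised with pyrrolidine and AcOH to the racemic enedione F10, which is ketalised at C4 with (2R,3R)-butane-2,3-diol (p-TsOH, 4 Å MS). The two diastereomeric ketals are separated by chromatography or crystallisation, and the one derived from the (R)-enedione, the butanediol ketal F11, is hydrolysed (PPTS, acetone/H2O) to enantiopure 6, where the route is rejoined.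

Further compounds
F1 | step 19 | 3-bromo-2-chlorofuran | Clc1occc1Br
F2 | step 19 | 2-chlorofuran-3-yl ketone analogue of 21 | C=C1[C@@H](O[Si](C)(C)C(C)(C)C)C[C@@]2(CO[Si](C(C)C)(C(C)C)C(C)C)C(OS(=O)(=O)C(F)(F)F)=CC=C[C@@H]2[C@@]1(C)CC(=O)c1ccoc1Cl
F3 | step 19 | 2-chlorofuran-3-yl dithiolane analogue of 22 | C=C1[C@@H](O[Si](C)(C)C(C)(C)C)C[C@@]2(CO[Si](C(C)C)(C(C)C)C(C)C)C(OS(=O)(=O)C(F)(F)F)=CC=C[C@@H]2[C@@]1(C)CC1(SCCS1)c1ccoc1Cl
F4 | step 19 | 2-chlorofuran-3-yl diol analogue of 23 | C=C1[C@@H](O)C[C@@]2(CO)C(OS(=O)(=O)C(F)(F)F)=CC=C[C@@H]2[C@@]1(C)CC1(SCCS1)c1ccoc1Cl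
F5 | step 19 | 2-chlorofuran-3-yl dienyl lactone alcohol, analogue of 24 | C=C1[C@@H](O)C[C@@]23COC(=O)C2=CC=C[C@@H]3[C@@]1(C)CC1(SCCS1)c1ccoc1Cl
F6 | step 19 | ring C closed 7β-alcohol (deacetyl 27) | C=C1[C@@H](O)C[C@@]23COC(=O)C2=CC[C@H]2c4occc4C4(SCCS4)C[C@]1(C)[C@@H]23
F7 | step 17 | furan-3-yl keto diol dienyl triflate | C=C1[C@@H](O)C[C@@]2(CO)C(OS(=O)(=O)C(F)(F)F)=CC=C[C@@H]2[C@@]1(C)CC(=O)c1ccoc1
F8 | step 17 | furan-3-yl keto dienyl lactone 7β-alcohol | C=C1[C@@H](O)C[C@@]23COC(=O)C2=CC=C[C@@H]3[C@@]1(C)CC(=O)c1ccoc1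
F9 | step 17 | furan-3-yl keto dienyl lactone 7β-acetate | C=C1[C@@H](OC(C)=O)C[C@@]23COC(=O)C2=CC=C[C@@H]3[C@@]1(C)CC(=O)c1ccoc1
F10 | step 4 | racemic 6 | O=C1CCC2(CO[Si](C(C)C)(C(C)C)C(C)C)C(=O)CCCC2=C1C
F11 | step 4 | C4 (2R,3R)-butane-2,3-diol ketal of (8aR)-6 | O=C1CC[C@@]2(CO[Si](C(C)C)(C(C)C)C(C)C)C3(O[C@H](C)[C@@H](C)O3)CCCC2=C1C
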